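The constants of the candidate steps are not given, so any reckoning has to stand on the two earlier runs, green and amber.

| flask | J | D | remark | time |
|---|---|---|---|---|
| green | 0.020 M | 1.2 equiv | run made earlier |  |
| amber | 0.25 M | 1.2 equiv | run made earlier |  |
| south | 0.040 M | 1.20 equiv |  | 3.0 h |
| south-west | 0.080 M | 1.20 equiv |  | 3.0 h |
| north | 0.15 M | 1.20 equiv |  | 3.0 h |
| west | 0.30 M | 1.20 equiv |  | 3.0 h |

- green (time / h: Q / %): 0.250: 0.7; 0.333: 1.9; 0.500: 2.5; 0.833: 2.6; 1.33: 4.4; 2.00: 5.4; 3.00: 6.5
- amber (time / h: Q / %): 0.250: 0; 0.333: 0.5; 0.500: 0; 0.833: 2.0; 1.33: 8.8; 2.00: 17.5; 3.00: 24.4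

(standard deviation of a reading: 1 percentage point)

- amount of Q at the end, in percent of the J charged for south, south-west, north, west, in this order
- the shape of the row from first to last (rises, then falls / falls all the way / falls, then rises / hardly changes / rises all the way)

- D is a solid; its amount is given per volume of the solution
- candidate steps: J -> L; Z -> G; L + G -> Q; D <-> Z; Z <-> E; L -> X
- at the start none of D is in solution
- "hardly changes" means that all values lie within two and a half points (for a concentration: within two and a half percent of the largest)

In the first instants both flasks start with D wholly solid. At 0.500 h, amber reads Q 0% and green 2.5%, readings too near their scatter of 1 percentage point to rank the two flasks. In the middle, the readings of amber pass those of green, from 2.0% against 2.6% at 0.833 h to 8.8% against 4.4% at 1.33 h. Towards the end, the ratio of amber's reading to green's goes on rising, from 2.00 at 1.33 h to 3.75 at 3.00 h.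

The end readings of the two runs give a slope on logarithmic axes:

n = ln(Q amber / Q green) / ln(c_J amber / c_J green) = 0.524

This n, the yield order, is the percent change of the yield of Q per percent change of the charge of J, at equal equivalents of D and equal time. A positive n means the row climbs. An n of minus one means that c_Q at the end no longer grows with the charge. Amber's c_Q is 0.0610 M, so two cases stand for west:

mean n kept: 26.8%

n of minus one: 20.3%

D is a solid, so its dissolved amount may stop growing with the charge, and then c_Q may too, which is the second case. The readings do not choose between the cases, so this reckoning puts west between 20.3% and 26.8% and leaves open whether the row rises all the way or rises, then falls.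

The forecast gives 10.5%, 16%, 21% and 25.5%, rises all the way, and expects “flattening rather than a clear fall”.

The flasks give 13.4%, 20.2%, 24.5% and 21.9%: the row rises, then falls.

    J → L (k = 0.0240 min⁻¹)
    Z → G (k = 0.0130 min⁻¹)
    L + G → Q (k = 0.160 L mol⁻¹ min⁻¹)
    D ⇌ Z, rate k4*(cs4 - [Z]) while solid is left; crystals form when [Z] > cs4 (solubility = 0.110 M, k = 0.0350 min⁻¹)
    Z ⇌ E (K = 1.60, k = 0.0210 min⁻¹)
    L → X (k = 0.0140 min⁻¹)

From north to west, n is −0.162, and the row turns at 0.17 M; west holds D 48.3% at 1.50 h, north 0%. From south to south-west, n is 0.592, beside a local order of 0.47 at south-west. In south at 3.00 h, L goes to X at 3.6 times its rate to Q, a selectivity factor. South then holds Q 13.4% against X 73.9%.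

Readings and results stem from a simulated flask on assumed constants; the scatter is artificial.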